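The propellane is opened at the three bonds around the C4a–C9a axis (β-carboline locants; primed locants for the methoxyindole): C4a–C4b, N9–C9a and C9a–C4'. The route exploits that the unsubstituted benzo ring with N9 is a phenylhydrazine retron and that C4a is an enolisable, oxygen-bearing carbon next to the C9a ketone of a 2,3-dioxopiperidine whose C1 lactam blocks the other flank. One chiral-acid-mediated operation on the racemic 4-(indol-5-yloxy)piperidine-2,3-dione and phenylhydrazine (ene-hydrazine formation, [3,3] shift, loss of ammonia, aza-Friedel–Crafts closure at C4') builds the indoline and dihydrofuran rings and both quaternary stereocentres. Detosylation, lactam reduction and aminomethylation finish.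

Key step: step 9

Remark on locants: piperidine locants are used up to compound 11; C3 and C4 of the piperidinedione become C9a and C4a.
Remark on structures: all structures were checked atom by atom and are consistent; the C9a descriptor is S in lactams 15 and 16 and R in 17 and 18 only because C1 loses CIP rank on reduction, the geometry being unchanged.
Remark on racemates: racemic compounds with two stereocentres (4, 10) are drawn as one enantiomer to show the relative configuration.
Remark on precursor design: the connectivity of the key-step precursor is kept; the N1' sulfonyl group stays on through step 9 because it damps the arene enough to stop it attacking the C9a ketone, and the hydrazone is therefore formed before any acid is added.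
Assumption: the sense of induction of the spirocyclic phosphoric acid cannot be predicted reliably; the enantiomer of the acid is chosen to deliver the (4aS) series.

Step 1
Reactants: 1 1-methylpiperidin-2-one
Product: 3 1-methyl-5,6-dihydropyridin-2(1H)-one, via 3-phenylselanyl lactam 2 (not isolated)
Conditions: LiN(iPr)2, THF, −78 °C; PhSeCl, −78 °C; then H2O2 (30% aq.), pyridine, CH2Cl2, 0 °C → rt
Reagents that add atoms: none
Why: α-Selenenylation of the lithium lactam enolate followed by selenoxide syn-elimination should give the conjugated lactam, since only C4 offers a β-hydrogen.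

Step 2
Reactants: 3 1-methyl-5,6-dihydropyridin-2(1H)-one
Product: 4 racemic 3,4-epoxy-1-methylpiperidin-2-one
Conditions: dimethyldioxirane (acetone solution), CH2Cl2, rt
Reagents that add atoms: dimethyldioxirane, CC1(C)OO1
Why: Dioxirane epoxidation of an electron-poor conjugated alkene is a concerted oxygen transfer that should give the necessarily cis-fused epoxide as a racemate, and the volatile by-product lets this small polar compound be isolated by evaporation.

Step 3
Reactants: 5 3-methoxy-4-nitrophenol
Product: 6 4-(benzyloxy)-2-methoxy-1-nitrobenzene
Conditions: BnBr, K2CO3, DMF, 50 °C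
Reagents that add atoms: benzyl bromide, BrCc1ccccc1
Why: Williamson etherification of the acidic nitrophenol should protect the future C5' oxygen for the Grignard step.

Step 4
Reactants: 6 4-(benzyloxy)-2-methoxy-1-nitrobenzene
Product: 7 5-(benzyloxy)-7-methoxy-1H-indole
Conditions: CH2=CHMgBr (3.2 equiv), THF, −45 °C
Reagents that add atoms: vinylmagnesium bromide, C=C[Mg]Br
Why: Bartoli indole synthesis: the nitroso arene formed by the first equivalent is O-vinylated, [3,3] rearrangement occurs at the only free ortho carbon, and the ortho methoxy group that the reaction needs ends up at C7.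

Step 5
Reactants: 7 5-(benzyloxy)-7-methoxy-1H-indole
Product: 8 5-(benzyloxy)-7-methoxy-1-tosyl-1H-indole
Conditions: NaH, TsCl, DMF, 0 °C → rt
Reagents that add atoms: 4-methylbenzenesulfonyl chloride, Cc1ccc(S(Cl)(=O)=O)cc1
Why: N-Sulfonylation of the sodium indolide should install a group that protects the pyrrole ring from the later oxidation and tempers the arene for step 9.

Step 6
Reactants: 8 5-(benzyloxy)-7-methoxy-1-tosyl-1H-indole
Product: 9 7-methoxy-1-tosyl-1H-indol-5-ol
Conditions: H2 (1 atm), Pd/C, EtOAc–EtOH, rt
Reagents that add atoms: none
Why: Hydrogenolysis of the benzyl aryl ether over palladium should free the phenol, the C2–C3 bond of an N-sulfonyl indole being inert under these mild conditions.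

Step 7
Reactants: 4 racemic 3,4-epoxy-1-methylpiperidin-2-one; 9 7-methoxy-1-tosyl-1H-indol-5-ol
Product: 10 racemic trans-3-hydroxy-4-[(7-methoxy-1-tosylindol-5-yl)oxy]-1-methylpiperidin-2-one
Conditions: Cs2CO3 (0.3 equiv), DMF, 70 °C
Reagents that add atoms: none
Why: Base-catalysed SN2 opening of the α,β-epoxy amide by the phenoxide should occur at C4, the carbon remote from the carbonyl group, with inversion to give the trans product, while the substoichiometric base keeps the medium buffered by the phenol and spares the sulfonamide.

Step 8
Reactants: 10 racemic trans-3-hydroxy-4-[(7-methoxy-1-tosylindol-5-yl)oxy]-1-methylpiperidin-2-one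
Product: 11 racemic 4-[(7-methoxy-1-tosylindol-5-yl)oxy]-1-methylpiperidine-2,3-dione
Conditions: Dess–Martin periodinane, pyridine, CH2Cl2, 0 °C → rt
Reagents that add atoms: none
Why: Dess–Martin oxidation of an α-hydroxy amide to the α-keto amide should proceed under buffered non-aqueous conditions that leave the N-sulfonyl indole and the aryl ether alone; the remaining C4 centre is enolisable and its configuration is irrelevant.

Step 9
Reactants: 11 racemic 4-[(7-methoxy-1-tosylindol-5-yl)oxy]-1-methylpiperidine-2,3-dione; 12 phenylhydrazine
Product: 15 (4aS,9aS)-N1'-tosyl propellane lactam, via phenylhydrazone 13 (not isolated), via 3H-indole 14 (not isolated)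
Conditions: 4 Å MS, toluene, rt (no acid); then STRIP [6,6'-bis(2,4,6-triisopropylphenyl)-1,1'-spirobiindane-7,7'-diyl hydrogen phosphate, 10 mol %, as the single enantiomer that gives 15], Amberlite CG50 (carboxylic acid resin), toluene, 45 °C
Reagents that add atoms: none
Why: Proposed new method: hydrazone 13 can tautomerise only toward C4a because C1 is a lactam carbonyl, so both enantiomers of 11 pass through one achiral ene-hydrazine conjugated to C1=O, and the chiral phosphate bound to it should choose the face of C4a on which the [3,3] shift makes the C4a–C4b bond. Rearomatisation, 5-exo-trig addition of the aniline nitrogen to the C9a iminium carbon (indoline ring) and loss of ammonia give 3H-indole 14, which cannot aromatise because C4a is quaternary; C4' then adds to the protonated C9a=N9 bond in a 5-exo-trig aza-Friedel–Crafts closure (dihydrofuran ring) of the geometry known from the cyclisation of α-aryloxy ketones to benzofurans. The closest known reaction types are the phosphoric-acid-catalysed enantioselective Fischer indolisation, the interrupted Fischer indolisation of α-branched ketones to 3H-indoles and the Brønsted-acid-promoted arylation of 3H-indoles. C4a is set under catalyst control in the sigmatropic step and C9a under substrate control, since the short C4a–O–C5' tether lets C4' reach only the imine face syn to oxygen. The step needs the rearrangement to precede any Friedel–Crafts attack on the C9a ketone or hydrazone carbon, which the sulfonyl-damped arene, the acid-free formation of 13 and the low electrophilicity of a hydrazone should secure, and it needs arylation by C4' and not C6', which the para methoxy group, the naphthol-like bond fixation of a 5-oxyindole and the flanking of C6' by two alkoxy groups should favour. The weakly acidic resin takes up the ammonia so that the catalyst is not neutralised.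

Step 10
Reactants: 15 (4aS,9aS)-N1'-tosyl propellane lactam
Product: 16 (4aS,9aS)-N1'-H propellane lactam
Conditions: KOH, MeOH–THF–H2O, 60 °C
Reagents that add atoms: none
Why: Alkaline cleavage of the N-arylsulfonyl indole (attack at sulfur, indolide as leaving group) should free N1' without touching the hindered tertiary lactam or the quaternary centres, and it is placed before the reduction so that no basic amine meets sulfonate by-products.

Step 11
Reactants: 16 (4aS,9aS)-N1'-H propellane lactam
Product: 17 (4aS,9aR)-propellane amine
Conditions: LiAlH4, THF, 0 → 65 °C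
Reagents that add atoms: none
Why: LiAlH4 reduction of the tertiary lactam through the hemiaminal aluminate and iminium ion should give the N-methylpiperidine; the two N–H groups are only deprotonated and the quaternary stereocentres cannot epimerise.

Step 12
Reactants: 17 (4aS,9aR)-propellane amine
Product: 18 target, the 3'-(dimethylaminomethyl) derivative of 17
Conditions: N,N-dimethylmethyleneiminium iodide, MeCN–CH2Cl2, 0 °C → rt; then aq. NaOH
Reagents that add atoms: N,N-dimethylmethyleneiminium iodide (Eschenmoser's salt), C=[N+](C)C.[I-]
Why: Mannich aminomethylation with the preformed iminium salt should occur at C3', the most nucleophilic carbon, and the absence of free formaldehyde avoids a methylene bridge between N9 and C3'.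

Compound list
1 | 1-methylpiperidin-2-one | CN1CCCCC1=O | starting material
2 | 1-methyl-3-(phenylselanyl)piperidin-2-one (racemic, not isolated) | CN1CCCC([Se]c2ccccc2)C1=O | intermediate
3 | 1-methyl-5,6-dihydropyridin-2(1H)-one | CN1CCC=CC1=O | intermediate
4 | racemic cis-fused 3,4-epoxy-1-methylpiperidin-2-one (3-methyl-7-oxa-3-azabicyclo[4.1.0]heptan-2-one) | CN1CC[C@@H]2O[C@@H]2C1=O | intermediate
5 | 3-methoxy-4-nitrophenol | COc1cc(O)ccc1[N+](=O)[O-] | starting material
6 | 4-(benzyloxy)-2-methoxy-1-nitrobenzene | COc1cc(OCc2ccccc2)ccc1[N+](=O)[O-] | intermediate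
7 | 5-(benzyloxy)-7-methoxy-1H-indole | COc1cc(OCc2ccccc2)cc2cc[nH]c12 | intermediate
8 | 5-(benzyloxy)-7-methoxy-1-tosyl-1H-indole | COc1cc(OCc2ccccc2)cc2ccn(S(=O)(=O)c3ccc(C)cc3)c12 | intermediate
9 | 7-methoxy-1-tosyl-1H-indol-5-ol | COc1cc(O)cc2ccn(S(=O)(=O)c3ccc(C)cc3)c12 | intermediate
10 | racemic trans-3-hydroxy-4-[(7-methoxy-1-tosylindol-5-yl)oxy]-1-methylpiperidin-2-one | COc1cc(O[C@@H]2CCN(C)C(=O)[C@H]2O)cc2ccn(S(=O)(=O)c3ccc(C)cc3)c12 | intermediate
11 | racemic 4-[(7-methoxy-1-tosylindol-5-yl)oxy]-1-methylpiperidine-2,3-dione | COc1cc(OC2CCN(C)C(=O)C2=O)cc2ccn(S(=O)(=O)c3ccc(C)cc3)c12 | intermediate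
12 | phenylhydrazine | NNc1ccccc1 | starting material
13 | 3-phenylhydrazone of 11 (racemic at C4, not isolated) | COc1cc(OC2CCN(C)C(=O)C2=NNc2ccccc2)cc2ccn(S(=O)(=O)c3ccc(C)cc3)c12 | intermediate
14 | (4aS)-4a-[(7-methoxy-1-tosylindol-5-yl)oxy]-2-methyl-3,4-dihydro-4aH-β-carbolin-1(2H)-one, the 3H-indole with C9a=N9 (not isolated) | COc1cc(O[C@]23CCN(C)C(=O)C2=Nc2ccccc23)cc2ccn(S(=O)(=O)c3ccc(C)cc3)c12 | intermediate
15 | (4aS,9aS)-N1'-tosyl propellane lactam: 2-methyl-hexahydro-β-carbolin-1-one bridged across C4a–C9a by the 7-methoxy-1-tosylindole (C4a–O–C5', C9a–C4') | COc1cc2c(c3ccn(S(=O)(=O)c4ccc(C)cc4)c13)[C@@]13C(=O)N(C)CC[C@]1(O2)c1ccccc1N3 | intermediate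
16 | (4aS,9aS)-N1'-H propellane lactam | COc1cc2c(c3cc[nH]c13)[C@@]13C(=O)N(C)CC[C@]1(O2)c1ccccc1N3 | intermediate
17 | (4aS,9aR)-propellane amine (C1 methylene) | COc1cc2c(c3cc[nH]c13)[C@@]13CN(C)CC[C@]1(O2)c1ccccc1N3 | intermediate
18 | target, (4aS,9aR), 3'-(dimethylaminomethyl)-7'-methoxy propellane | COc1cc2c(c3c(CN(C)C)c[nH]c13)[C@@]13CN(C)CC[C@]1(O2)c1ccccc1N3 | target

Total step count: 12. Longest linear sequence: 10 steps (5 → 18, steps 3 to 12).

Steps most likely to fail

Step 9. The sigmatropic shift of a conjugated ene-hydrazine may be too slow under a weak chiral acid, so that 1,4-elimination of the aryloxide from the hydrazone or attack of the arene on the hydrazone carbon takes over. Face selection on an N-unsubstituted ene-hydrazine may also be poor, or the closure may stall at 14. Since C4a is already fixed in 14, a stalled closure could be driven by a stronger achiral acid once 13 is consumed. The fallback sets out from 11 and 12 and comes back at 15, using known chemistry only. Hydrazone 13 would be made as in step 9 and heated in acetic acid, the classical medium for Fischer indolisation of α-branched ketones, to give the racemic 3H-indole F1. Trifluoroacetic acid in CH2Cl2 would then effect the acid-promoted intramolecular arylation to the racemic lactam F2. Preparative chromatography on a polysaccharide chiral stationary phase would separate 15 from its antipode F3.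

Step 7. The hindered, weakly nucleophilic phenoxide may open the epoxide slowly, attack at C3 may compete, or the sulfonyl group may migrate to oxygen at the temperature needed. The fallback sets out from 9 and comes back at 11, bypassing 10 and step 8. Phenol 9 would be alkylated with ethyl 2,4-dibromobutanoate (K2CO3, acetone) at the activated α-carbon to give ethyl 4-bromo-2-(aryloxy)butanoate F4. The sodium salt of ethyl N-methyloxamate (NaH, DMF) would displace the primary bromide to give the oxamate diester F5. Dieckmann cyclisation of the α-aryloxy ester enolate onto the oxamate ester (LiN(SiMe3)2, THF, −78 °C) would close the ring to ethyl 4-(aryloxy)-1-methyl-2,3-dioxopiperidine-4-carboxylate F6. Krapcho dealkoxycarbonylation (LiCl, wet DMSO, heat) would then give 11.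

Step 12. Aminomethylation may go to N9 or to the aniline ring, or may be slow at C3', which lies peri to the quaternary C9a. The fallback sets out from 17 and comes back at 18. Vilsmeier–Haack reaction (POCl3, DMF, 0 °C) would give the C3' N,N-dimethyliminium salt F7, which would be reduced in the same flask with NaBH4 in MeOH to the dimethylaminomethyl group. Any amidinium formed at N9 would be reduced to an aminal that hydrolyses on aqueous acid work-up.

Further compounds
F1 | step 9 | racemic 3H-indole (racemate of 14) | COc1cc(OC23CCN(C)C(=O)C2=Nc2ccccc23)cc2ccn(S(=O)(=O)c3ccc(C)cc3)c12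
F2 | step 9 | racemic N1'-tosyl propellane lactam (15 plus its antipode) | COc1cc2c(c3ccn(S(=O)(=O)c4ccc(C)cc4)c13)[C@@]13C(=O)N(C)CC[C@]1(O2)c1ccccc1N3.COc1cc2c(c3ccn(S(=O)(=O)c4ccc(C)cc4)c13)[C@]13C(=O)N(C)CC[C@@]1(O2)c1ccccc1N3
F3 | step 9 | (4aR,9aR)-N1'-tosyl propellane lactam, antipode of 15 | COc1cc2c(c3ccn(S(=O)(=O)c4ccc(C)cc4)c13)[C@]13C(=O)N(C)CC[C@@]1(O2)c1ccccc1N3
F4 | step 7 | racemic ethyl 4-bromo-2-[(7-methoxy-1-tosylindol-5-yl)oxy]butanoate | COc1cc(OC(CCBr)C(=O)OCC)cc2ccn(S(=O)(=O)c3ccc(C)cc3)c12
F5 | step 7 | racemic ethyl 4-[(ethoxyoxalyl)(methyl)amino]-2-[(7-methoxy-1-tosylindol-5-yl)oxy]butanoate | COc1cc(OC(CCN(C)C(=O)C(=O)OCC)C(=O)OCC)cc2ccn(S(=O)(=O)c3ccc(C)cc3)c12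
F6 | step 7 | racemic ethyl 4-[(7-methoxy-1-tosylindol-5-yl)oxy]-1-methyl-2,3-dioxopiperidine-4-carboxylate | COc1cc(OC2(C(=O)OCC)CCN(C)C(=O)C2=O)cc2ccn(S(=O)(=O)c3ccc(C)cc3)c12
F7 | step 12 | C3' N,N-dimethyliminium chloride of 17 (not isolated) | COc1cc2c(c3c(C=[N+](C)C)c[nH]c13)[C@@]13CN(C)CC[C@]1(O2)c1ccccc1N3.[Cl-]
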